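(The data stem from a simulated flask with constants of no real substance, noise included.)

At early times the midnight run, which is this very flask followed so far, looks finished: by 4.00 min the first end groups stand near 17.2% and barely move afterwards. When you repeat the run, watch the links instead.

- midnight: first end groups 20 mM; second end groups 1.1 equiv; one-sided end groups 0.20 mM; protic impurity 2 mM; the very flask that is asked about, followed so far
- flask: first end groups 20 mM; second end groups 1.10 equiv; one-sided end groups 0.200 mM; protic impurity 2.00 mM; time 40 min

midnight run (percent of the first end groups charged)

| time / min | links / % | first end groups / % |
|---|---|---|
| 1.50 | 77.1 | 21.4 |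
| 4.00 | 81.2 | 17.2 |
| 8.00 | 81.9 | 17.0 |
| 20.0 | 80.7 | 16.8 |

(standard deviation of a reading: 0.5 percentage points)

- each monomer carries two end groups and one-sided end groups one, which caps an end: a chain counts once for every two ends that are left, dead ends included; the units are half of the end groups of the two monomers charged
- steps that have been proposed: first end groups + second end groups -> links; first end groups + one-sided end groups -> capped ends; links -> over-reaction product; second end groups + protic impurity -> quenched reagent; second end groups -> decomposed reagent
- a link that another step uses up counts as cut, two dead ends; so do two ends of one kind that react with each other

- average number of monomer units in a chain (unreacted monomers counted as chains of one) at 40 min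
- part of the first end groups that has reacted at 40 min

1. Count chains. Let U be the units, half of the monomer end groups charged: U = 21.0 mM. Each standing link, with L their concentration, removes one chain, and a cut link stops counting, so the average number of units in a chain is dp = U/(U − L).

2. First way to L. The first end groups read on average A = 17.0% from 4.00 min on, so c, the part of them that has reacted, is 83.0%. Subtract the one-sided end groups' charge, taken as capped, and the links made are M = 16.4 mM.

3. Second way. The links reading at 20.0 min gives L = 16.1 mM.

4. The two ways part by 1.3 percentage points, against a scatter of 0.5 points per reading, so this is a weak signal. The first way cheats: a reacted first end group stays reacted, so M still counts a link that was later cut.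

5. Read the gap as first-order loss. The cut constant k, the fraction of standing links lost per minute, is ln(M/L)/t = 7.99 × 10⁻⁴ min⁻¹. By 40 min the cut share of links made is 3.15%, which leaves L = 15.9 mM and my dp of 4.12.

6. The forecast gives 4.1 and 83.1%, holding that “links are slowly being cut”.

The flask gives dp = 4.12 and c = 82.9%.

    first end groups + second end groups → links (k = 3.24 M⁻¹ s⁻¹)
    first end groups + one-sided end groups → capped ends (k = 400 M⁻¹ s⁻¹)
    links → over-reaction product (k = 1.24 × 10⁻⁵ s⁻¹)
    second end groups + protic impurity → quenched reagent (k = 65.4 M⁻¹ s⁻¹)
    second end groups → decomposed reagent (k = 0.00668 s⁻¹)

From 4.00 min to 40 min, c goes from 82.7% to 82.9% while dp falls from 4.46 to 4.12. In this flask, k puts the cut links at 2.58% of the first end groups charged, and the over-reaction product stands at 2.38%. In the neighbour flask, the same flask with 50 mM of first end groups, k puts the cut links at 2.96%, and that neighbour flask holds 2.74% of over-reaction product.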